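The carbocycle (C3, C4, C5, C20, C26, C27; atom labels follow the target SMILES) is opened at C3–C4 and C26–C27. The step exploits the 1,4 relationship, across C5 and the spiro carbon C20, between the nucleophilic enamine carbon C4 of the azepine ring and the electrophilic β-carbon C26 of the butenolide: (E)-1-nitrobut-1-ene is a two-carbon acceptor–donor unit that bridges them. One operation thus closes the cyclohexene, forms two C–C bonds and sets C3, C24, C26 and C27. Its precursor is bicyclic enamine 21, a pyrrolo[1,2-a]azepine bearing the spiro α-methylbutenolide at C20 and the saturated methyl lactone at C11; nitro-to-hydroxyl exchange at C27 completes the target.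

Key step: step 14

Remark: C27 is planar in ketone 30, so the C27 configuration of nitro compound 28 (drawn with nitro trans to ethyl) is not carried into the target and either C27 epimer serves.

Remark: the substrate gives no reliable control of C20 in step 9; the route plans for separation of the C20 epimers after step 10.

**Route**

Step 1
Reactants: 1 N-Boc-O-benzyl-L-homoserine
Product: 3 tert-butyl N-[(2S)-4-(benzyloxy)-1-oxobutan-2-yl]carbamate, via acylimidazole 2 (not isolated)
Conditions: CDI, CH2Cl2, 0 °C; then i-Bu2AlH (DIBAL-H), −78 °C; aq. sodium potassium tartrate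
Reagents that add atoms: none
Why: One-pot activation of the acid as its acylimidazole and hydride reduction at −78 °C should stop at the aldehyde (stable tetrahedral aluminium adduct), and the carbamate-protected centre C11, taken from L-homoserine, should keep its configuration if the crude aldehyde is used at once.

Step 2
Reactants: 3 tert-butyl N-[(2S)-4-(benzyloxy)-1-oxobutan-2-yl]carbamate; 4 ethyl 2-[(trimethylsilyl)methyl]prop-2-enoate
Product: 6 tert-butyl N-[(1S)-3-(benzyloxy)-1-[(2S)-4-methylidene-5-oxooxolan-2-yl]propyl]carbamate, via hydroxy ester 5 (not isolated)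
Conditions: SnCl4, CH2Cl2, −78 → −40 °C; then TsOH·H2O (cat.), CH2Cl2, rt
Reagents that add atoms: none
Why: Chelation-controlled Hosomi–Sakurai allylation: SnCl4 bridges the aldehyde oxygen and the NH-carbamate, the allylsilane attacks the chelate on the face away from the C11 side chain to give the syn (threo) amino alcohol, which sets C12 (S), and acid-catalysed lactonisation then closes the α-methylene lactone.

Step 3
Reactants: 6 tert-butyl N-[(1S)-3-(benzyloxy)-1-[(2S)-4-methylidene-5-oxooxolan-2-yl]propyl]carbamate
Product: 7 tert-butyl N-[(1S)-3-hydroxy-1-[(2S,4S)-4-methyl-5-oxooxolan-2-yl]propyl]carbamate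
Conditions: H2 (1 atm), Pd/C, EtOAc–MeOH, rt
Reagents that add atoms: none
Why: Heterogeneous hydrogenation should deliver hydrogen to the exocyclic alkene on the lactone face opposite the C12 substituent, which puts the new methyl group cis to it and sets C14 (S), while the same catalyst hydrogenolyses the benzyl ether.

Step 4
Reactants: 7 tert-butyl N-[(1S)-3-hydroxy-1-[(2S,4S)-4-methyl-5-oxooxolan-2-yl]propyl]carbamate
Product: 8 tert-butyl N-[(1S)-1-[(2S,4S)-4-methyl-5-oxooxolan-2-yl]-3-oxopropyl]carbamate
Conditions: Dess–Martin periodinane, NaHCO3, CH2Cl2, 0 °C → rt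
Reagents that add atoms: none
Why: Buffered Dess–Martin oxidation of a primary alcohol to the aldehyde; carbamate and lactone are inert and no stereocentre is touched.

Step 5
Reactants: 8 tert-butyl N-[(1S)-1-[(2S,4S)-4-methyl-5-oxooxolan-2-yl]-3-oxopropyl]carbamate; 9 ethyl 2-(bromomethyl)prop-2-enoate
Product: 11 tert-butyl N-[(1S)-2-(4-methylidene-5-oxooxolan-2-yl)-1-[(2S,4S)-4-methyl-5-oxooxolan-2-yl]ethyl]carbamate (both epimers at the new carbinol carbon C20), via hydroxy ester 10 (not isolated)
Conditions: Zn dust, THF–sat. aq. NH4Cl, rt; then TsOH·H2O (cat.), CH2Cl2, rt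
Reagents that add atoms: none
Why: Zinc-mediated Barbier allylation of the aldehyde followed by lactonisation should give the second α-methylene lactone; C20 forms as an epimer mixture that is made planar in step 7.

Step 6
Reactants: 11 tert-butyl N-[(1S)-2-(4-methylidene-5-oxooxolan-2-yl)-1-[(2S,4S)-4-methyl-5-oxooxolan-2-yl]ethyl]carbamate
Product: 12 tert-butyl N-[(1S)-2-(4-methyl-5-oxo-2,5-dihydrofuran-2-yl)-1-[(2S,4S)-4-methyl-5-oxooxolan-2-yl]ethyl]carbamate (C20 epimers)
Conditions: RhCl3·3H2O (5 mol%), EtOH, 75 °C
Reagents that add atoms: none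
Why: Rhodium-hydride-mediated migration of the exocyclic double bond into the ring should give the more stable trisubstituted α-methylbutenolide; the saturated lactone has no alkene and is not affected.

Step 7
Reactants: 12 tert-butyl N-[(1S)-2-(4-methyl-5-oxo-2,5-dihydrofuran-2-yl)-1-[(2S,4S)-4-methyl-5-oxooxolan-2-yl]ethyl]carbamate
Product: 13 tert-butyl N-[(1S)-2-[4-methyl-5-(triisopropylsilyloxy)furan-2-yl]-1-[(2S,4S)-4-methyl-5-oxooxolan-2-yl]ethyl]carbamate
Conditions: TIPSOTf (1.2 equiv), Et3N, CH2Cl2, 0 °C; non-aqueous work-up, used crude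
Reagents that add atoms: triisopropylsilyl trifluoromethanesulfonate, CC(C)[Si](OS(=O)(=O)C(F)(F)F)(C(C)C)C(C)C
Why: Soft enolisation: O-silylation with loss of the γ-proton converts only the butenolide into the aromatic 2-silyloxyfuran (the saturated lactone is not enolised by Et3N), and both C20 epimers converge on one furan.

Step 8
Reactants: 14 6-bromohexan-1-ol
Product: 15 6-bromohexanal
Conditions: Dess–Martin periodinane, NaHCO3, CH2Cl2, rt; used fresh
Reagents that add atoms: none
Why: Dess–Martin oxidation of a primary alcohol to the aldehyde; the primary bromide is inert.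

Step 9
Reactants: 13 tert-butyl N-[(1S)-2-[4-methyl-5-(triisopropylsilyloxy)furan-2-yl]-1-[(2S,4S)-4-methyl-5-oxooxolan-2-yl]ethyl]carbamate; 15 6-bromohexanal
Product: 16 tert-butyl N-[(1S)-2-[(2S)-2-(6-bromo-1-hydroxyhexyl)-4-methyl-5-oxo-2,5-dihydrofuran-2-yl]-1-[(2S,4S)-4-methyl-5-oxooxolan-2-yl]ethyl]carbamate (carbinol epimers; C20 S epimer shown)
Conditions: BF3·OEt2 (1.1 equiv), CH2Cl2, −78 °C
Reagents that add atoms: none
Why: Vinylogous Mukaiyama aldol reaction: the BF3-activated aldehyde is attacked by the γ-carbon of the silyloxyfuran, which forms C5–C20 and the quaternary centre C20; the furan faces are distinguished only by the remote C11 centre, so both C20 epimers are expected and the (S)-epimer is isolated after step 10.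

Step 10
Reactants: 16 tert-butyl N-[(1S)-2-[(2S)-2-(6-bromo-1-hydroxyhexyl)-4-methyl-5-oxo-2,5-dihydrofuran-2-yl]-1-[(2S,4S)-4-methyl-5-oxooxolan-2-yl]ethyl]carbamate
Product: 17 tert-butyl N-[(1S)-2-[(2S)-2-(6-bromohexanoyl)-4-methyl-5-oxo-2,5-dihydrofuran-2-yl]-1-[(2S,4S)-4-methyl-5-oxooxolan-2-yl]ethyl]carbamate (separated from its C20 epimer)
Conditions: Dess–Martin periodinane, NaHCO3, CH2Cl2, 0 °C → rt; chromatography
Reagents that add atoms: none
Why: Dess–Martin oxidation of the secondary alcohol removes the carbinol centre, so only the two C20-epimeric ketones remain; these are diastereomers and should separate on silica.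

Step 11
Reactants: 17 tert-butyl N-[(1S)-2-[(2S)-2-(6-bromohexanoyl)-4-methyl-5-oxo-2,5-dihydrofuran-2-yl]-1-[(2S,4S)-4-methyl-5-oxooxolan-2-yl]ethyl]carbamate
Product: 21 pyrrolo[1,2-a]azepine enamine (C4=C5) with the spiro α-methylbutenolide at C20 (S) and the (2S,4S)-4-methyl-5-oxooxolan-2-yl group at C11 (S), via ammonium trifluoroacetate 18 (not isolated), via bromopentyl spiro-pyrroline 19 (not isolated), via bicyclic iminium bromide 20 (not isolated)
Conditions: TFA, CH2Cl2, 0 °C; NaHCO3 (solid), 4 Å MS, MeCN, 0 °C → rt, filter; NaI (0.2 equiv), MeCN, 65 °C; then Et3N, rt; used crude under argon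
Reagents that add atoms: none
Why: Carbamate acidolysis, condensation of the freed amine with the C5 ketone to the five-membered cyclic imine, intramolecular N-alkylation by the primary halide (Finkelstein-assisted) to the seven-membered iminium ion and deprotonation at C4, the only α-carbon bearing hydrogen, should give the enamine; imine formation is run cold so that it outpaces acyl transfer from the lactone to nitrogen, and base is withheld until N-alkylation is complete to disfavour C-alkylation through the enamine tautomer.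

Step 12
Reactants: 22 nitromethane; 23 propanal
Product: 24 1-nitrobutan-2-ol
Conditions: KOtBu (5 mol%), THF–t-BuOH, 0 °C
Reagents that add atoms: none
Why: Base-catalysed Henry (nitroaldol) addition.

Step 13
Reactants: 24 1-nitrobutan-2-ol
Product: 26 (E)-1-nitrobut-1-ene, via nitro mesylate 25 (not isolated)
Conditions: MsCl (1.1 equiv), Et3N (2.2 equiv), CH2Cl2, −10 → 0 °C; distilled
Reagents that add atoms: none
Why: Mesylation and E1cB elimination of the β-nitro mesylate give the conjugated nitroalkene as its more stable E isomer.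

Step 14
Reactants: 21 pyrrolo[1,2-a]azepine enamine; 26 (E)-1-nitrobut-1-ene
Product: 28 pentacyclic C27-nitro analogue of the target (3R,11S,12S,14S,20S,24S,26S,27S), via nitroalkyl enamine 27 (not isolated)
Conditions: 26 (1.3 equiv), toluene, 4 Å MS, −20 °C → rt; then DBU (0.2 equiv), rt; AcOH quench at −20 °C
Reagents that add atoms: none
Why: Michael–Michael (formal [4+2]) annulation of the kind known for enamines and nitroalkenes that carry a second acceptor: C4 adds to the nitroalkene β-carbon (C4–C3) to give an iminium nitronate (27 after proton transfer), the nitronate carbon C27 adds to the butenolide β-carbon C26 (C27–C26), loss of the C4 proton restores the enamine and the lactone enolate is protonated at C24. The cyclohexene (C3, C4, C5, C20, C26, C27) closes in the second addition by a 6-exo-trig attack of the nitronate, promoted by DBU. C26 is fixed by the tether, which reaches only the butenolide face that carries C5 and so makes the ring fusion cis; C24 results from protonation of the enolate on the convex face, away from the new ring. C3 is expected with ethyl pseudo-axial and anti to O21, the arrangement that avoids allylic 1,2-strain with C10 in the closing transition state and in the product, although the first addition alone does not guarantee it; DBU lets the nitronate centre C27 equilibrate, and C27 is erased in step 15. The selectivities needed are C-attack at C4, secured because C20 is quaternary so that C4 is the only nucleophilic enamine carbon, and closure onto the butenolide only, secured because the second lactone is saturated.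

Step 15
Reactants: 28 pentacyclic C27-nitro compound
Product: 30 pentacyclic C27 ketone (other stereocentres as in 28), via sodium nitronate 29 (not isolated)
Conditions: NaOMe (1.0 equiv), MeOH–THF, 0 °C, 10 min; then aq. TiCl3, NH4OAc (pH 5–6), 0 °C → rt; NaHCO3 work-up
Reagents that add atoms: water, O
Why: Reductive Nef reaction: the nitronate is reduced by TiCl3 to the imine, which hydrolyses to the ketone; the single equivalent of methoxide is consumed at once by the acidic nitro C–H so the lactones stay closed, the buffered reductive medium spares the enamine (it re-forms from its iminium salt on basic work-up), and strong base is avoided because the product is a β-acyloxy ketone; C27 becomes planar.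

Step 16
Reactants: 30 pentacyclic C27 ketone
Product: 31 target CNP0154902.1 (3R,11S,12S,14S,20S,24S,26S,27S)
Conditions: NaBH4, MeOH–THF, −40 °C; AcOH quench at −40 °C
Reagents that add atoms: none
Why: Chemoselective borohydride reduction of the ketone beside two lactones; hydride should reach C27 from the convex face of the cis-fused bicycle, because the pseudo-axial lactone oxygen O21 blocks the axial trajectory, giving the alcohol cis to the lactone and trans to ethyl, and the cold acidic quench prevents acyl migration from O21 to the new alkoxide.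

**Compound list**

1 | N-Boc-O-benzyl-L-homoserine | CC(C)(C)OC(=O)N[C@@H](CCOCc1ccccc1)C(=O)O | starting material
2 | acylimidazole of 1 | CC(C)(C)OC(=O)N[C@@H](CCOCc1ccccc1)C(=O)n1ccnc1 | intermediate
3 | tert-butyl N-[(2S)-4-(benzyloxy)-1-oxobutan-2-yl]carbamate | CC(C)(C)OC(=O)N[C@@H](CCOCc1ccccc1)C=O | intermediate
4 | ethyl 2-[(trimethylsilyl)methyl]prop-2-enoate | C=C(C[Si](C)(C)C)C(=O)OCC | starting material
5 | ethyl (4S,5S)-7-(benzyloxy)-5-[(tert-butoxycarbonyl)amino]-4-hydroxy-2-methylideneheptanoate | CC(C)(C)OC(=O)N[C@@H](CCOCc1ccccc1)[C@@H](O)CC(=C)C(=O)OCC | intermediate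
6 | tert-butyl N-[(1S)-3-(benzyloxy)-1-[(2S)-4-methylidene-5-oxooxolan-2-yl]propyl]carbamate | CC(C)(C)OC(=O)N[C@@H](CCOCc1ccccc1)[C@@H]1CC(=C)C(=O)O1 | intermediate
7 | tert-butyl N-[(1S)-3-hydroxy-1-[(2S,4S)-4-methyl-5-oxooxolan-2-yl]propyl]carbamate | CC(C)(C)OC(=O)N[C@@H](CCO)[C@@H]1C[C@H](C)C(=O)O1 | intermediate
8 | tert-butyl N-[(1S)-1-[(2S,4S)-4-methyl-5-oxooxolan-2-yl]-3-oxopropyl]carbamate | CC(C)(C)OC(=O)N[C@@H](CC=O)[C@@H]1C[C@H](C)C(=O)O1 | intermediate
9 | ethyl 2-(bromomethyl)prop-2-enoate | C=C(CBr)C(=O)OCC | starting material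
10 | ethyl (6S)-6-[(tert-butoxycarbonyl)amino]-4-hydroxy-2-methylidene-6-[(2S,4S)-4-methyl-5-oxooxolan-2-yl]hexanoate (carbinol epimers) | CC(C)(C)OC(=O)N[C@@H](CC(O)CC(=C)C(=O)OCC)[C@@H]1C[C@H](C)C(=O)O1 | intermediate
11 | tert-butyl N-[(1S)-2-(4-methylidene-5-oxooxolan-2-yl)-1-[(2S,4S)-4-methyl-5-oxooxolan-2-yl]ethyl]carbamate (C20 epimers) | CC(C)(C)OC(=O)N[C@@H](CC1CC(=C)C(=O)O1)[C@@H]2C[C@H](C)C(=O)O2 | intermediate
12 | tert-butyl N-[(1S)-2-(4-methyl-5-oxo-2,5-dihydrofuran-2-yl)-1-[(2S,4S)-4-methyl-5-oxooxolan-2-yl]ethyl]carbamate (C20 epimers) | CC(C)(C)OC(=O)N[C@@H](CC1C=C(C)C(=O)O1)[C@@H]2C[C@H](C)C(=O)O2 | intermediate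
13 | tert-butyl N-[(1S)-2-[4-methyl-5-(triisopropylsilyloxy)furan-2-yl]-1-[(2S,4S)-4-methyl-5-oxooxolan-2-yl]ethyl]carbamate | CC(C)(C)OC(=O)N[C@@H](Cc1cc(C)c(O[Si](C(C)C)(C(C)C)C(C)C)o1)[C@@H]2C[C@H](C)C(=O)O2 | intermediate
14 | 6-bromohexan-1-ol | OCCCCCCBr | starting material
15 | 6-bromohexanal | O=CCCCCCBr | intermediate
16 | aldol adduct, quaternary C20 (S), carbinol epimers | CC(C)(C)OC(=O)N[C@@H](C[C@@]1(OC(=O)C(C)=C1)C(O)CCCCCBr)[C@@H]2C[C@H](C)C(=O)O2 | intermediate
17 | γ-(6-bromohexanoyl) butenolide, C20 (S) | CC(C)(C)OC(=O)N[C@@H](C[C@@]1(OC(=O)C(C)=C1)C(=O)CCCCCBr)[C@@H]2C[C@H](C)C(=O)O2 | intermediate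
18 | ammonium trifluoroacetate of the amino ketone | [NH3+][C@@H](C[C@@]1(OC(=O)C(C)=C1)C(=O)CCCCCBr)[C@@H]2C[C@H](C)C(=O)O2.[O-]C(=O)C(F)(F)F | intermediate
19 | 2-(5-bromopentyl)-1-pyrroline, spiro butenolide at C20 (S), lactone at C11 (S) | BrCCCCCC1=N[C@H]([C@@H]2C[C@H](C)C(=O)O2)C[C@@]13OC(=O)C(C)=C3 | intermediate
20 | bicyclic iminium bromide (C5=N6+) | C1C2=[N+](CCCC1)[C@H]([C@@H]3C[C@H](C)C(=O)O3)C[C@@]24OC(=O)C(C)=C4.[Br-] | intermediate
21 | pyrrolo[1,2-a]azepine enamine (C4=C5), spiro α-methylbutenolide at C20 (S), (2S,4S)-methyl lactone at C11 (S) | C1=C2N(CCCC1)[C@H]([C@@H]3C[C@H](C)C(=O)O3)C[C@@]24OC(=O)C(C)=C4 | intermediate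
22 | nitromethane | C[N+](=O)[O-] | starting material
23 | propanal | CCC=O | starting material
24 | 1-nitrobutan-2-ol | CCC(O)C[N+](=O)[O-] | intermediate
25 | 1-nitrobutan-2-yl methanesulfonate | CCC(OS(C)(=O)=O)C[N+](=O)[O-] | intermediate
26 | (E)-1-nitrobut-1-ene | CC/C=C/[N+](=O)[O-] | intermediate
27 | enamine 21 bearing a 1-nitrobutan-2-yl group at C4 (C3 as in the target) | CC[C@@H](C[N+](=O)[O-])C1=C2N(CCCC1)[C@H]([C@@H]3C[C@H](C)C(=O)O3)C[C@@]24OC(=O)C(C)=C4 | intermediate
28 | C27-nitro analogue of the target | CC[C@@H]1C2=C3N(CCCC2)[C@H]([C@@H]2C[C@H](C)C(=O)O2)C[C@@]32OC(=O)[C@@H](C)[C@H]2[C@H]1[N+](=O)[O-] | intermediate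
29 | sodium nitronate of 28 | CC[C@@H]1C2=C3N(CCCC2)[C@H]([C@@H]2C[C@H](C)C(=O)O2)C[C@@]32OC(=O)[C@@H](C)[C@H]2C1=[N+]([O-])[O-].[Na+] | intermediate
30 | C27 ketone | CC[C@@H]1C2=C3N(CCCC2)[C@H]([C@@H]2C[C@H](C)C(=O)O2)C[C@@]32OC(=O)[C@@H](C)[C@H]2C1=O | intermediate
31 | CNP0154902.1 | CC[C@@H]1C2=C3N(CCCC2)[C@H]([C@@H]2C[C@H](C)C(=O)O2)C[C@@]32OC(=O)[C@@H](C)[C@H]2[C@H]1O | target

**Step count**

Total step count: 16. Longest linear sequence: 13 steps (steps 1–7, 9–11, 14–16).

**Steps most likely to fail**

Step 14 (key step). Facial discrimination at C3 in the first addition may be poor. The sequence may also stop at the open adduct (or its cyclobutane or oxazine N-oxide valence isomers) because the nitronate does not add to the α,β-disubstituted butenolide. The fallback sets out from 21 and 26 and comes back at 30. Only the first conjugate addition is run (toluene, −20 °C, no base) and the nitroalkyl enamine 27 is isolated. Its primary nitro group is converted by the buffered TiCl3 Nef protocol into the α-ethyl aldehyde F1. A triazolium-derived N-heterocyclic carbene with catalytic amine base then adds the acyl-anion equivalent of C27 to C26 (intramolecular Stetter reaction). This closes the same six-membered ring and gives ketone 30 directly. C3 is α to a carbonyl group in F1 and 30 and can settle in its favoured pseudo-axial arrangement.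

Step 9. The two furan faces may not be distinguished at C20, and α-attack or retro-aldol cleavage on work-up may compete. The fallback sets out from 12 and comes back at 17. O-Acylation with 6-bromohexanoyl chloride and Et3N (CH2Cl2, 0 °C) gives the 2-acyloxyfuran F2. A chiral nucleophilic 4-(dimethylamino)pyridine catalyst (for example TADMAP, matched enantiomer) then moves the acyl group from oxygen to the γ-carbon C20 (Steglich-type O-to-C acyl transfer). The quaternary centre is formed under catalyst control and ketone 17 results without the aldol and oxidation pair; acyl transfer to the α-carbon is the competing pathway to watch.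

Step 11. Acyl transfer from the lactone to the freed amine may precede imine formation. C-alkylation at C4 through the enamine tautomer of the imine (five-membered carbocycle) may outrun the slower seven-membered N-alkylation. The fallback sets out from 13 and comes back at 21; it closes the seven-membered ring at C4–C10 by enamine C-alkylation. Aldol reaction of 13 with acetaldehyde (BF3·OEt2, −78 °C) gives the carbinol F3. Dess–Martin oxidation gives the methyl ketone F4, whose C20 epimers are separated. TFA then NaHCO3 gives the 2-methyl-1-pyrroline F5. Intermolecular N-alkylation with excess 1,4-diiodobutane (MeCN, 60 °C) gives the pyrrolinium iodide F6. i-Pr2NEt converts F6 into the exocyclic enamine F7, whose methylene carbon displaces the primary iodide to give the bicyclic iminium iodide F8. Deprotonation of F8 gives 21.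

Further compounds
F1 | step 14 | 2-substituted butanal: enamine 21 bearing a 1-oxobutan-2-yl group at C4 | CC[C@@H](C=O)C1=C2N(CCCC1)[C@H]([C@@H]3C[C@H](C)C(=O)O3)C[C@@]24OC(=O)C(C)=C4
F2 | step 9 | 2-(6-bromohexanoyloxy)furan analogue of 13 | CC(C)(C)OC(=O)N[C@@H](Cc1cc(C)c(OC(=O)CCCCCBr)o1)[C@@H]2C[C@H](C)C(=O)O2
F3 | step 11 | acetaldehyde aldol adduct, quaternary C20 (S), carbinol epimers | CC(C)(C)OC(=O)N[C@@H](C[C@@]1(OC(=O)C(C)=C1)C(C)O)[C@@H]2C[C@H](C)C(=O)O2
F4 | step 11 | γ-acetyl butenolide, C20 (S) | CC(C)(C)OC(=O)N[C@@H](C[C@@]1(OC(=O)C(C)=C1)C(C)=O)[C@@H]2C[C@H](C)C(=O)O2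
F5 | step 11 | 2-methyl-1-pyrroline with spiro butenolide at C20 (S) and lactone at C11 (S) | CC1=N[C@H]([C@@H]2C[C@H](C)C(=O)O2)C[C@@]13OC(=O)C(C)=C3
F6 | step 11 | N-(4-iodobutyl)-2-methyl-1-pyrrolinium iodide | CC1=[N+](CCCCI)[C@H]([C@@H]2C[C@H](C)C(=O)O2)C[C@@]13OC(=O)C(C)=C3.[I-]
F7 | step 11 | N-(4-iodobutyl)-2-methylidenepyrrolidine (exocyclic enamine) | C=C1N(CCCCI)[C@H]([C@@H]2C[C@H](C)C(=O)O2)C[C@@]13OC(=O)C(C)=C3
F8 | step 11 | bicyclic iminium iodide (cation of 20) | C1C2=[N+](CCCC1)[C@H]([C@@H]3C[C@H](C)C(=O)O3)C[C@@]24OC(=O)C(C)=C4.[I-]
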